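Atom labels follow labdane numbering: ring A = C1–C5 + C10, ring B = C5–C10, C18 = carboxyl carbon on C4, C17 = CH2 on C8, side chain C11–C16 on C9.
Retrosynthesis: after end-game cuts (C18 tert-butyl ester; 6-OAc from 6-OH; C8=C17 from a C8 ketone; 6-OH from the 6,7-epoxide of a C8(=O)–C7=C6 enone), the strategic cut is C4–C5, which opens ring A; then C9–C11 (enolate alkylation) and C10–C1 (conjugate addition).
Enabling feature: in the ring B enone, C5 is the γ-carbon of the C8 carbonyl, C4 is the α-carbon of the C18 ester, and C6 (oxygenated in the target) is the enone β-carbon; C4–C5 is therefore the bond of an oxidative coupling between an ester enolate and a dienolate.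
Forward: ring B is bought as 3-methylcyclohex-2-enone; the C1–C4/C18 chain is added at C10, the enone is re-formed on the far side, the (E)-dienyl chain is put on C9, and ring A is closed last on this monocyclic keto ester, used as a mixture of four diastereomers.
Stereochemistry: C10 from a copper–phosphoramidite conjugate addition; C4 from an iron bridge between the two enolate oxygens in the key step; C5 and C9 by equilibration to the trans-fused, equatorial isomer (all four diastereomers converge); C6 from epoxidation anti to the axial methyls on C4 and C10; the 12E alkene from commercial (E)-enynol.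

Key step: step 7

Remark on the chemistry: 3, 7, 8 and 12 are carried as epimer mixtures at the chain carbon that becomes C4 (12 also at C9); these centres are planar or equilibrating in the steps that fix them.

Step 1
Reactants: 1 tert-butyl propanoate; 2 3-bromoprop-1-ene (allyl bromide)
Product: 3 tert-butyl 2-methylpent-4-enoate (racemic)
Conditions: LiN(iPr)2, THF, −78 °C; then 2, −78 → 0 °C
Reagents that add atoms: none
Why: Alkylation of the lithium ester enolate with the allylic bromide (SN2) gives the branched chain, and the new stereocentre is left racemic because it becomes the planar enolate carbon C4 in step 7.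

Step 2
Reactants: 3 tert-butyl 2-methylpent-4-enoate; 4 3-methylcyclohex-2-en-1-one
Product: 7 tert-butyl 2-methyl-5-[(1R)-1-methyl-3-oxocyclohexyl]pentanoate, via alkylzirconocene chloride 5 (not isolated), via trimethylsilyl enol ether 6 (not isolated)
Conditions: Cp2ZrHCl, CH2Cl2, 23 °C; then CuCl (cat.), AgNTf2 (cat.), binaphthol-derived phosphoramidite ligand (cat.), 4, Me3SiCl, Et2O, 23 °C; dilute aq. HCl
Reagents that add atoms: none
Why: Hydrozirconation of the terminal alkene followed by copper-catalysed asymmetric conjugate addition of the primary alkylzirconium to the β-methyl enone creates the quaternary C10, whose R configuration is set by the chiral copper–phosphoramidite catalyst (ligand enantiomer chosen accordingly), while the tert-butyl ester is inert to the organozirconium.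

Step 3
Reactants: 7 tert-butyl 2-methyl-5-[(1R)-1-methyl-3-oxocyclohexyl]pentanoate
Product: 8 tert-butyl 2-methyl-5-[(1R)-1-methyl-5-oxocyclohex-3-en-1-yl]pentanoate
Conditions: 2-iodoxybenzoic acid, DMSO/PhF, 70 °C
Reagents that add atoms: none
Why: Dehydrogenation of the ketone with 2-iodoxybenzoic acid can give only one enone (C8=O, C7=C6) because the quaternary C10 leaves a β-hydrogen on the C7–C6 side alone, and no stereocentre is touched.

Step 4
Reactants: 9 (2E)-3-methylpent-2-en-4-yn-1-ol
Product: 10 (2E)-3-methylpenta-2,4-dien-1-ol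
Conditions: H2 (1 atm), Pd/CaCO3 poisoned with Pb(OAc)2, quinoline, EtOAc, 0 °C
Reagents that add atoms: none
Why: Lindlar semihydrogenation reduces the terminal alkyne to the vinyl group and leaves the E trisubstituted alkene, the later C12=C13, unchanged.

Step 5
Reactants: 10 (2E)-3-methylpenta-2,4-dien-1-ol
Product: 11 (3E)-5-bromo-3-methylpenta-1,3-diene
Conditions: PBr3, pyridine (cat.), Et2O, −10 °C; used at once
Reagents that add atoms: phosphorus tribromide, BrP(Br)Br
Why: Bromination of the primary allylic alcohol with PBr3 (SN2 on the phosphite ester) keeps the E geometry.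

Step 6
Reactants: 8 tert-butyl 2-methyl-5-[(1R)-1-methyl-5-oxocyclohex-3-en-1-yl]pentanoate; 11 (3E)-5-bromo-3-methylpenta-1,3-diene
Product: 12 tert-butyl 2-methyl-5-{(1R)-1-methyl-6-[(2E)-3-methylpenta-2,4-dien-1-yl]-5-oxocyclohex-3-en-1-yl}pentanoate
Conditions: LiN(iPr)2, THF, −78 °C; then 11, DMPU, −78 → −30 °C
Reagents that add atoms: none
Why: Kinetic deprotonation of the enone at the α′-carbon C9 and SN2 alkylation with the primary allylic bromide attach the side chain, and the C9 configuration is not controlled here because C9 is equilibrated in step 8.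

Step 7
Reactants: 12 tert-butyl 2-methyl-5-{(1R)-1-methyl-6-[(2E)-3-methylpenta-2,4-dien-1-yl]-5-oxocyclohex-3-en-1-yl}pentanoate
Product: 14 tert-butyl (1S,4aR,8aR)-1,4a-dimethyl-5-[(2E)-3-methylpenta-2,4-dien-1-yl]-6-oxo-1,2,3,4,4a,5,6,8a-octahydronaphthalene-1-carboxylate (cis ring fusion; epimer mixture at the ring carbon that bears the side chain), via potassium lithium bis-enolate 13 (not isolated)
Conditions: KN(SiMe3)2, THF, −78 → 0 °C; LiN(iPr)2, −78 °C; Fe(acac)3 (2.3 equiv), THF, −78 → 23 °C; 0.01 mol/L
Reagents that add atoms: none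
Why: Proposed new method: ligand exchange places both enolate oxygens of 13 (O on C8 of the extended dienolate and O on C18 of the ester enolate) on one trivalent iron centre, inner-sphere electron transfer generates an α-ester radical at C4 that bonds to the dienolate γ-carbon C5, and a second Fe(acac)3 oxidises the resulting enone radical anion, so that two electrons are removed overall and divalent iron is left. The closest known reaction type is the intramolecular oxidative heterocoupling of a ketone enolate with an ester or amide enolate by Fe(acac)3 or soluble divalent copper carboxylates, which also builds quaternary carbon; new here is that the ketone partner reacts through the γ-carbon of its dienolate. Ring A (C1–C5, C10) closes in a 6-exo-trig mode on the C5=C6 bond of the dienolate, whereas bonding to C7 would need an eight-membered ring. C4 is controlled by the iron bridge, which can span the oxygens on C8 and C18 only if C18 lies over ring B in the chair-like array; this puts the C4 methyl outside and gives the S configuration at C4 (C18 trans to the C10 methyl) from either C4 epimer of 12. C5 is set by the C1–C3 tether, which delivers C4 to the face of C5 on the side of C1 and should give mainly the cis ring fusion, corrected in step 8. The step needs site selectivity for C5 over the α′-carbon C9: the potassium dienolate is formed under equilibrating conditions, where the extended isomer should be favoured over the cross-conjugated one at the hindered methine C9, and closure at C9 would have to join three contiguous fully substituted carbons.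

Step 8
Reactants: 14 tert-butyl (1S,4aR,8aR)-1,4a-dimethyl-5-[(2E)-3-methylpenta-2,4-dien-1-yl]-6-oxo-1,2,3,4,4a,5,6,8a-octahydronaphthalene-1-carboxylate
Product: 15 tert-butyl (1S,4aR,5S,8aS)-1,4a-dimethyl-5-[(2E)-3-methylpenta-2,4-dien-1-yl]-6-oxo-1,2,3,4,4a,5,6,8a-octahydronaphthalene-1-carboxylate
Conditions: KOtBu (0.2 equiv), tBuOH/THF, 23 °C, argon
Reagents that add atoms: none
Why: Base-catalysed equilibration through the extended dienolate (C5) and the α′-enolate (C9) should funnel the C5/C9 epimer mixture to the thermodynamic isomer, with H on C5 anti to the C10 methyl (trans ring fusion) and the C9 side chain equatorial.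

Step 9
Reactants: 15 tert-butyl (1S,4aR,5S,8aS)-1,4a-dimethyl-5-[(2E)-3-methylpenta-2,4-dien-1-yl]-6-oxo-1,2,3,4,4a,5,6,8a-octahydronaphthalene-1-carboxylate
Product: 16 tert-butyl (1S,4aR,5S,7S,8S,8aS)-7,8-epoxy-1,4a-dimethyl-5-[(2E)-3-methylpenta-2,4-dien-1-yl]-6-oxodecahydronaphthalene-1-carboxylate
Conditions: H2O2 (30% aq.), NaOH, MeOH, 0 °C
Reagents that add atoms: hydrogen peroxide, OO
Why: Weitz–Scheffer nucleophilic epoxidation touches only the enone, and hydroperoxide should add to C6 from the face opposite to the axial methyl groups on C4 and C10, which fixes the C6–O configuration that the target keeps.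

Step 10
Reactants: 16 tert-butyl (1S,4aR,5S,7S,8S,8aS)-7,8-epoxy-1,4a-dimethyl-5-[(2E)-3-methylpenta-2,4-dien-1-yl]-6-oxodecahydronaphthalene-1-carboxylate
Product: 17 tert-butyl (1S,4aR,5S,8R,8aS)-8-hydroxy-1,4a-dimethyl-5-[(2E)-3-methylpenta-2,4-dien-1-yl]-6-oxodecahydronaphthalene-1-carboxylate
Conditions: SmI2 (2.2 equiv), THF/MeOH, −90 °C
Reagents that add atoms: none
Why: Reduction of the α,β-epoxy ketone by divalent samarium cleaves the C7–O bond by two single-electron transfers and gives the β-hydroxy ketone with the C6–O stereocentre unchanged.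

Step 11
Reactants: 17 tert-butyl (1S,4aR,5S,8R,8aS)-8-hydroxy-1,4a-dimethyl-5-[(2E)-3-methylpenta-2,4-dien-1-yl]-6-oxodecahydronaphthalene-1-carboxylate
Product: 18 tert-butyl (1S,4aS,5R,8R,8aS)-8-hydroxy-1,4a-dimethyl-6-methylidene-5-[(2E)-3-methylpenta-2,4-dien-1-yl]decahydronaphthalene-1-carboxylate
Conditions: Zn, CH2Br2, TiCl4, THF/CH2Cl2, 0 → 23 °C
Reagents that add atoms: dibromomethane, BrCBr
Why: Lombardo methylenation with the non-basic zinc–titanium methylene reagent should convert the hindered, enolisable C8 ketone into the exocyclic alkene without epimerising C9 or eliminating the β-hydroxyl.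

Step 12
Reactants: 18 tert-butyl (1S,4aS,5R,8R,8aS)-8-hydroxy-1,4a-dimethyl-6-methylidene-5-[(2E)-3-methylpenta-2,4-dien-1-yl]decahydronaphthalene-1-carboxylate
Product: 19 tert-butyl (1S,4aS,5R,8R,8aS)-8-acetoxy-1,4a-dimethyl-6-methylidene-5-[(2E)-3-methylpenta-2,4-dien-1-yl]decahydronaphthalene-1-carboxylate
Conditions: Ac2O, DMAP, pyridine, 40 °C
Reagents that add atoms: acetic anhydride, CC(=O)OC(C)=O
Why: DMAP-catalysed acylation of the equatorial C6 hydroxyl affects no stereocentre and, with the C8 carbonyl gone, cannot be followed by β-elimination.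

Step 13
Reactants: 19 tert-butyl (1S,4aS,5R,8R,8aS)-8-acetoxy-1,4a-dimethyl-6-methylidene-5-[(2E)-3-methylpenta-2,4-dien-1-yl]decahydronaphthalene-1-carboxylate
Product: 21 (1S,4aS,5R,8R,8aS)-8-acetoxy-1,4a-dimethyl-6-methylidene-5-[(2E)-3-methylpenta-2,4-dien-1-yl]decahydronaphthalene-1-carboxylic acid, via trimethylsilyl ester 20 (not isolated)
Conditions: Me3SiOTf, 2,6-lutidine, CH2Cl2, 0 °C; then pH 5 buffer
Reagents that add atoms: none
Why: Silyl triflate-mediated cleavage of the tert-butyl ester (loss of isobutene, silyl ester hydrolysed on work-up) frees the acid under buffered conditions that should leave the acetate, the exocyclic alkene and the diene intact.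

Compound list
1 | tert-butyl propanoate | CCC(=O)OC(C)(C)C | starting material
2 | 3-bromoprop-1-ene (allyl bromide) | C=CCBr | starting material
3 | tert-butyl 2-methylpent-4-enoate (racemic) | C=CCC(C)C(=O)OC(C)(C)C | intermediate
4 | 3-methylcyclohex-2-en-1-one | CC1=CC(=O)CCC1 | starting material
5 | chlorobis(cyclopentadienyl)[5-(tert-butoxy)-4-methyl-5-oxopentyl]zirconium | CC(CCC[Zr](Cl)(C1C=CC=C1)C1C=CC=C1)C(=O)OC(C)(C)C | intermediate
6 | tert-butyl 2-methyl-5-[(1R)-1-methyl-3-(trimethylsilyloxy)cyclohex-2-en-1-yl]pentanoate | C1=C(O[Si](C)(C)C)CCC[C@@]1(C)CCCC(C)C(=O)OC(C)(C)C | intermediate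
7 | tert-butyl 2-methyl-5-[(1R)-1-methyl-3-oxocyclohexyl]pentanoate (epimers at chain C2) | C1C(=O)CCC[C@@]1(C)CCCC(C)C(=O)OC(C)(C)C | intermediate
8 | tert-butyl 2-methyl-5-[(1R)-1-methyl-5-oxocyclohex-3-en-1-yl]pentanoate (epimers at chain C2) | C1C(=O)C=CC[C@@]1(C)CCCC(C)C(=O)OC(C)(C)C | intermediate
9 | (2E)-3-methylpent-2-en-4-yn-1-ol | C#C/C(C)=C/CO | starting material
10 | (2E)-3-methylpenta-2,4-dien-1-ol | C=C/C(C)=C/CO | intermediate
11 | (3E)-5-bromo-3-methylpenta-1,3-diene | C=C/C(C)=C/CBr | intermediate
12 | tert-butyl 2-methyl-5-{(1R)-1-methyl-6-[(2E)-3-methylpenta-2,4-dien-1-yl]-5-oxocyclohex-3-en-1-yl}pentanoate (epimers at ring C6 and chain C2) | C=C/C(C)=C/CC1C(=O)C=CC[C@@]1(C)CCCC(C)C(=O)OC(C)(C)C | intermediate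
13 | potassium lithium bis-enolate of 12 (extended dienolate O–C8=C7–C6=C5 and ester enolate at C4) | C=C/C(C)=C/CC1C([O-])=CC=C[C@@]1(C)CCCC(C)=C([O-])OC(C)(C)C.[K+].[Li+] | intermediate
14 | tert-butyl (1S,4aR,8aR)-1,4a-dimethyl-5-[(2E)-3-methylpenta-2,4-dien-1-yl]-6-oxo-1,2,3,4,4a,5,6,8a-octahydronaphthalene-1-carboxylate (cis-fused; epimers at the side-chain carbon) | C=C/C(C)=C/CC1C(=O)C=C[C@@H]2[C@@]1(C)CCC[C@]2(C)C(=O)OC(C)(C)C | intermediate
15 | tert-butyl (1S,4aR,5S,8aS)-1,4a-dimethyl-5-[(2E)-3-methylpenta-2,4-dien-1-yl]-6-oxo-1,2,3,4,4a,5,6,8a-octahydronaphthalene-1-carboxylate (trans-fused) | C=C/C(C)=C/C[C@@H]1C(=O)C=C[C@H]2[C@@]1(C)CCC[C@]2(C)C(=O)OC(C)(C)C | intermediate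
16 | tert-butyl (1S,4aR,5S,7S,8S,8aS)-7,8-epoxy-1,4a-dimethyl-5-[(2E)-3-methylpenta-2,4-dien-1-yl]-6-oxodecahydronaphthalene-1-carboxylate | C=C/C(C)=C/C[C@@H]1C(=O)[C@H]3O[C@H]3[C@H]2[C@@]1(C)CCC[C@]2(C)C(=O)OC(C)(C)C | intermediate
17 | tert-butyl (1S,4aR,5S,8R,8aS)-8-hydroxy-1,4a-dimethyl-5-[(2E)-3-methylpenta-2,4-dien-1-yl]-6-oxodecahydronaphthalene-1-carboxylate | C=C/C(C)=C/C[C@@H]1C(=O)C[C@@H](O)[C@H]2[C@@]1(C)CCC[C@]2(C)C(=O)OC(C)(C)C | intermediate
18 | tert-butyl (1S,4aS,5R,8R,8aS)-8-hydroxy-1,4a-dimethyl-6-methylidene-5-[(2E)-3-methylpenta-2,4-dien-1-yl]decahydronaphthalene-1-carboxylate | C=C/C(C)=C/C[C@@H]1C(=C)C[C@@H](O)[C@H]2[C@@]1(C)CCC[C@]2(C)C(=O)OC(C)(C)C | intermediate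
19 | tert-butyl (1S,4aS,5R,8R,8aS)-8-acetoxy-1,4a-dimethyl-6-methylidene-5-[(2E)-3-methylpenta-2,4-dien-1-yl]decahydronaphthalene-1-carboxylate | C=C/C(C)=C/C[C@@H]1C(=C)C[C@@H](OC(C)=O)[C@H]2[C@@]1(C)CCC[C@]2(C)C(=O)OC(C)(C)C | intermediate
20 | trimethylsilyl (1S,4aS,5R,8R,8aS)-8-acetoxy-1,4a-dimethyl-6-methylidene-5-[(2E)-3-methylpenta-2,4-dien-1-yl]decahydronaphthalene-1-carboxylate | C=C/C(C)=C/C[C@@H]1C(=C)C[C@@H](OC(C)=O)[C@H]2[C@@]1(C)CCC[C@]2(C)C(=O)O[Si](C)(C)C | intermediate
21 | (1S,4aS,5R,8R,8aS)-8-acetoxy-1,4a-dimethyl-6-methylidene-5-[(2E)-3-methylpenta-2,4-dien-1-yl]decahydronaphthalene-1-carboxylic acid | C=C/C(C)=C/C[C@@H]1C(=C)C[C@@H](OC(C)=O)[C@H]2[C@@]1(C)CCC[C@]2(C)C(=O)O | target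

Total step count: 13. Longest linear sequence: 11 steps (steps 1, 2, 3, 6, 7, 8, 9, 10, 11, 12, 13); steps 4 and 5 make the side-chain bromide.

Steps most likely to fail

Step 7 (Proposed new method). What may go wrong: enolisation of the ketone at C9 in place of C5, intermolecular instead of intramolecular coupling at iron, and loss of the iron bridge so that the C4 epimer forms. The fallback uses known chemistry, a photoredox radical cyclisation in place of the enolate coupling, and runs from 12 back to 14. Soft enolisation of 12 (tBuMe2SiOTf, Et3N, CH2Cl2, thermodynamic conditions) should give the extended silyl dienol ether tert-butyl 5-{(1R)-3-[(tert-butyldimethylsilyl)oxy]-1-methyl-2-[(2E)-3-methylpenta-2,4-dien-1-yl]cyclohexa-3,5-dien-1-yl}-2-methylpentanoate F1. Deprotonation of its ester with LiN(iPr)2 and quenching with CBr4 gives the tertiary α-bromo ester tert-butyl 2-bromo-5-{(1R)-3-[(tert-butyldimethylsilyl)oxy]-1-methyl-2-[(2E)-3-methylpenta-2,4-dien-1-yl]cyclohexa-3,5-dien-1-yl}-2-methylpentanoate F2. Irradiation with blue light in the presence of Ru(bpy)3Cl2 and 2,6-lutidine in MeCN, the known photoredox alkylation of silyl enol ethers by α-bromo esters, generates the C4 radical, which closes ring A 6-exo onto C5 of the silyloxy diene; oxidation of the allylic radical and loss of the silyl group give 14. In this variant C4 is under steric control only, so the ratio at C4 would have to be determined and the epimers separated.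

Step 8. What may go wrong: an equilibrium that does not lie far enough on the side of the trans ring fusion, migration of the double bond out of conjugation, or autoxidation of the dienolate. The fallback closes the ring by backside displacement, so that C5 is set by inversion and not by an equilibrium, and runs from 12 back to 15. The silyl dienol ether F1, made as above, is brominated at its γ-carbon with N-bromosuccinimide (THF, −78 °C), expected anti to the pseudo-axial C10 methyl, to give the γ-bromo enone tert-butyl 5-{(1S)-2-bromo-1-methyl-6-[(2E)-3-methylpenta-2,4-dien-1-yl]-5-oxocyclohex-3-en-1-yl}-2-methylpentanoate F3. LiN(iPr)2 (THF, −78 → 0 °C) then forms the ester enolate, which displaces bromide at C5 with inversion in a 6-exo-tet alkylation and places C4 on the face of the C10 methyl, which is the trans ring fusion of 15; the C9 centre would then be equilibrated under the basic conditions of step 9.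

Step 2. What may go wrong: incomplete hydrozirconation next to the ester, slow transfer of the functionalised alkyl group to copper, or low enantioselectivity. The fallback exchanges the roles of the two C10 substituents and runs from 3 back to 7. Hydroboration of 3 with 9-BBN gives the borane tert-butyl 5-(9-borabicyclo[3.3.1]nonan-9-yl)-2-methylpentanoate F4, which is coupled in the same flask with 3-bromocyclohex-2-en-1-one (Suzuki–Miyaura coupling, PdCl2(dppf), K3PO4, THF/H2O) to the enone tert-butyl 2-methyl-5-(3-oxocyclohex-1-en-1-yl)pentanoate F5. Copper-catalysed asymmetric conjugate addition of AlMe3 (copper thiophene-2-carboxylate, chiral phosphoramidite ligand, Et2O, −30 °C) then adds the methyl group to C10 and gives 7 after aqueous work-up.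

Further compounds
F1 | step 7 | tert-butyl 5-{(1R)-3-[(tert-butyldimethylsilyl)oxy]-1-methyl-2-[(2E)-3-methylpenta-2,4-dien-1-yl]cyclohexa-3,5-dien-1-yl}-2-methylpentanoate | C=C/C(C)=C/CC1C(O[Si](C)(C)C(C)(C)C)=CC=C[C@@]1(C)CCCC(C)C(=O)OC(C)(C)C
F2 | step 7 | tert-butyl 2-bromo-5-{(1R)-3-[(tert-butyldimethylsilyl)oxy]-1-methyl-2-[(2E)-3-methylpenta-2,4-dien-1-yl]cyclohexa-3,5-dien-1-yl}-2-methylpentanoate | C=C/C(C)=C/CC1C(O[Si](C)(C)C(C)(C)C)=CC=C[C@@]1(C)CCCC(C)(Br)C(=O)OC(C)(C)C
F3 | step 8 | tert-butyl 5-{(1S)-2-bromo-1-methyl-6-[(2E)-3-methylpenta-2,4-dien-1-yl]-5-oxocyclohex-3-en-1-yl}-2-methylpentanoate | C=C/C(C)=C/CC1C(=O)C=CC(Br)[C@@]1(C)CCCC(C)C(=O)OC(C)(C)C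
F4 | step 2 | tert-butyl 5-(9-borabicyclo[3.3.1]nonan-9-yl)-2-methylpentanoate | CC(CCCB1C2CCCC1CCC2)C(=O)OC(C)(C)C
F5 | step 2 | tert-butyl 2-methyl-5-(3-oxocyclohex-1-en-1-yl)pentanoate | O=C1C=C(CCCC(C)C(=O)OC(C)(C)C)CCC1
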